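The readings were computed on assumed constants; scatter was added.

The first nucleophile in Friday's flask stands beside the second nucleophile and the substrate, and the readings follow two products, target and other capture product; I took it that the first nucleophile gives target and the second gives the other capture product.

| setting | Friday's | Wednesday's | flask |
|---|---|---|---|
| substrate | 0.48 M | 0.48 M | 0.48 M |
| first nucleophile | 0.24 M | 0.16 M | 0.240 M |
| second nucleophile | 0.72 M | 0.72 M | 0.720 M |
| remark | the very flask that is asked about, followed so far | run made earlier |  |
| time |  |  | 20 min |

- Friday's (time / s: target / %, other capture product / %): 20.0: 6.6, 54.0; 40.0: 5.5, 71.8; 60.0: 6.3, 79.1; 80.0: 6.9, 82.1; 90.0: 6.7, 83.0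
- Wednesday's (time / min: target / %, other capture product / %): 4.00: 5.9, 86.9; 8.00: 6.3, 86.6; 12.0: 5.3, 86.3; 15.0: 5.2, 87.3; 20.0: 5.8, 86.2

(readings scatter by 0.5 percentage points)



- ratio of target to other capture product at 0.40 s
- ratio of target to other capture product at 20 min

As the zero of my scale I took the statistical case, in which each nucleophile takes substrate in proportion to its charge, so that the ratio of target to other capture product equals the charge ratio ρ = 0.333.

The readings form a ladder. On the first rung, in Friday's flask, target already read 6.6% at 20.0 s and 6.7% at 90.0 s, so its rise lay before the first reading, and 0.40 s stands on that unread rung. On the next rung, Friday's other capture product climbed from 54.0% to 83.0% over the same readings. On the last rung, Wednesday's flask read 86.9% of other capture product at 4.00 min and 86.2% at 20.0 min, a plateau as read.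

I set Friday's last target reading over Wednesday's last other capture product reading, borrowing the plateau from a flask charged with less first nucleophile, and this gave my estimate of 0.0777 for 20 min. That makes the selectivity factor S, the ratio divided by ρ, 0.233, below the statistical case. Wednesday's flask read S = 0.303. For 0.40 s I committed to no number of my own.

The forecast gave 1.8 for 0.40 s and 0.074 for 20 min, and said of the early target: “Target comes from a fast, nearly self-limiting burst, weakly dependent on first nucleophile”.

The flask gave 2.28 at 0.40 s and 0.0765 at 20 min.

    2 first nucleophile → self-condensation product (k = 2.90 L mol⁻¹ s⁻¹)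
    first nucleophile + intermediate → target (k = 17.0 L mol⁻¹ s⁻¹)
    second nucleophile + intermediate → other capture product (k = 1.80 L mol⁻¹ s⁻¹)
    substrate ⇌ intermediate (K = 0.0770, k = 0.190 s⁻¹)
    first nucleophile + target → over-reaction product (k = 0.240 L mol⁻¹ s⁻¹)
    target ⇌ isomer of the product (K = 1.30, k = 0.0950 s⁻¹)

Target and other capture product stood level at 8.32% after 0.0375 min. S in this flask was 6.83 at 0.40 s and 0.229 at 20 min. In a flask otherwise the same but charged with 0.41 M of first nucleophile, the ratio at 20 min was 0.0897, which makes S = 0.158.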